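**Assumption and labels:** the SMILES is taken literally, including absolute configuration. Atoms carry eremophilane numbers (ring A = C1–C5, C10; ring B = C5–C10; C14 = CH3 on C5, C15 = CH3 on C4, C11–C13 = isopropenyl on C7), and α is the face opposite C14. In these terms the target is the 3α,9α-bis[(Z)-hex-2-enoate] of 4β,5β-dimethyl-7α-isopropenyl-10αH-trans-decalin-3α,8α,9α-triol.

**Retrosynthetic overview**
1. Target 19 ⇐ 8-O-silyl 3α,9α-diol 15: esterify both equatorial alcohols with hex-2-ynoic acid, Lindlar, desilylate.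
2. 15 ⇐ trans-fused Δ7-ene-3,9-dione 9: isopropenyl cuprate to C7 (anti to C14) with enolate silylation, Li/NH3 at C3, Rubottom at C8, hydride at C9.
3. 9 ⇐ enone-aldehyde 8 by the key C3–C4 bond: the C3 aldehyde reacts as an acyl anion (Breslow intermediate) and adds across the vinyl group on C5, closing ring A onto ring B.
4. 8 ⇐ 3-methylcyclohex-2-enone 1 (ring B, bought): catalytic asymmetric conjugate vinylation sets C5, the enolate is propargylated at C10, then enone formation and anti-Markovnikov alkyne hydration.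
5. Ring order: ring B from the start, ring A in step 4; only C5 is set by a chiral catalyst, all other centres follow from it.

**Route**

Step 1
Reactants: 1 3-methylcyclohex-2-en-1-one; 2 vinylmagnesium bromide; 3 3-bromoprop-1-yne
Product: 5 3-methyl-2-(prop-2-yn-1-yl)-3-vinylcyclohexan-1-one (quaternary carbon as in (S)-3-methyl-3-vinylcyclohexanone; C2 epimers), via aluminium enolate 4 (not isolated)
Conditions: 2, Me2AlCl, Et2O, −30 °C; 1, Cu(O2C-2-thienyl) (5 mol %), chiral aminophosphine ligand (SimplePhos type, 10 mol %), −30 °C; then MeLi, THF, 3, −30 → 0 °C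
Reagents that add atoms: vinylmagnesium bromide C=C[Mg]Br; 3-bromoprop-1-yne C#CCBr
Why: Copper-catalysed asymmetric conjugate addition of an alkenylalane to a β-substituted enone (Alexakis/Hoveyda type) creates the C5 quaternary centre (vinyl = C4/C15, ligand enantiomer chosen so that C14 is β), and the regiodefined aluminium enolate, activated as its methyl ate complex, is C-alkylated at C10, whose configuration does not matter because it is epimerised in step 4.

Step 2
Reactants: 5 3-methyl-2-(prop-2-yn-1-yl)-3-vinylcyclohexan-1-one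
Product: 7 5-methyl-6-(prop-2-yn-1-yl)-5-vinylcyclohex-2-en-1-one (quaternary centre unchanged; C6 epimers), via phenylselanyl ketone 6 (not isolated)
Conditions: LDA (1.0 equiv), THF, −78 °C; PhSeCl; then H2O2, pyridine, CH2Cl2, 0 °C
Reagents that add atoms: none
Why: Kinetic deprotonation takes the unhindered C8 methylene rather than the tertiary C10 hydrogen, and selenation followed by selenoxide syn-elimination (Reich) can only give the Δ7 enone; no stereocentre is formed.

Step 3
Reactants: 7 5-methyl-6-(prop-2-yn-1-yl)-5-vinylcyclohex-2-en-1-one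
Product: 8 3-(6-methyl-2-oxo-6-vinylcyclohex-3-en-1-yl)propanal
Conditions: [CpRu(MeCN)(6-tBu-2-Ph2P-pyridine)2]PF6 (3 mol %), H2O, acetone, 70 °C
Reagents that add atoms: water O
Why: Grotjahn-type ruthenium-catalysed anti-Markovnikov hydration of the terminal alkyne gives the C3 aldehyde under neutral conditions that leave the enone and the vinyl group untouched; no stereocentre is formed.

Step 4
Reactants: 8 3-(6-methyl-2-oxo-6-vinylcyclohex-3-en-1-yl)propanal
Product: 9 4β,5β-dimethyl-10αH-trans-decal-7-ene-3,9-dione [4a,5-dimethyl-4a,5,8,8a-tetrahydronaphthalene-1,6(4H,7H)-dione]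
Conditions: N-mesityl cycloalkane-fused thiazolium perchlorate (20 mol %), DBU (40 mol %), 1,4-dioxane, 120 °C, 0.02 M; then DBU, rt
Reagents that add atoms: none
Why: Proposed new method: the thiazolylidene turns the C3 aldehyde into its Breslow (acyl-anion) intermediate, whose enaminol carbon bonds to the internal vinyl carbon C4 while the O–H proton goes to C15 in a concerted Conia-ene-like step, closing ring A as a 2-methylcyclohexanone (six-membered, helped by the quaternary C5, with the conjugated C9 carbonyl only a poor, reversible benzoin acceptor); the closest known reaction is the Glorius NHC-catalysed intramolecular hydroacylation of unactivated alkenes (2-allyloxybenzaldehydes to 3-methylchromanones), and C4 and C10, both α to a carbonyl, then equilibrate under DBU to the trans-fused isomer with equatorial 4β-methyl (an estimated several-to-one preference at each centre, the minor epimers being recycled).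

Step 5
Reactants: 9 4β,5β-dimethyl-10αH-trans-decal-7-ene-3,9-dione; 10 2-bromopropene
Product: 12 9-(tert-butyldimethylsilyloxy)-7α-isopropenyl-4β,5β-dimethyl-10αH-trans-decal-8-en-3-one, via lithium enolate 11 (not isolated)
Conditions: 10, t-BuLi (2 equiv), Et2O, −78 °C; CuI (0.5 equiv); 9, −78 °C; then TBSCl, HMPA, Et3N, −78 °C → rt
Reagents that add atoms: 2-bromopropene C=C(C)Br; tert-butyldimethylsilyl chloride CC(C)(C)[Si](C)(C)Cl
Why: Gilman cuprate conjugate addition to the Δ7-en-9-one comes from the α face, anti to the axial C14 methyl that is 1,3 to C7, setting 7α-isopropenyl, and O-silylation of the regiodefined enolate both masks C9 and marks C8 for oxidation; the saturated C3 ketone does not react with the cuprate.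

Step 6
Reactants: 12 9-(tert-butyldimethylsilyloxy)-7α-isopropenyl-4β,5β-dimethyl-10αH-trans-decal-8-en-3-one
Product: 13 9-(tert-butyldimethylsilyloxy)-7α-isopropenyl-4β,5β-dimethyl-10αH-trans-decal-8-en-3α-ol
Conditions: Li, NH3(l), THF, t-BuOH, −78 °C; NH4Cl
Reagents that add atoms: none
Why: Dissolving-metal reduction of the C3 ketone is thermodynamically controlled and gives the equatorial 3α-alcohol (trans to the 4β-methyl), whereas hydride would be steered to the wrong face by the syn-axial C14; the silyl enol ether and the isolated isopropenyl group are inert.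

Step 7
Reactants: 13 9-(tert-butyldimethylsilyloxy)-7α-isopropenyl-4β,5β-dimethyl-10αH-trans-decal-8-en-3α-ol
Product: 14 8α-(tert-butyldimethylsilyloxy)-3α-hydroxy-7α-isopropenyl-4β,5β-dimethyl-10αH-trans-decalin-9-one
Conditions: mCPBA (1.05 equiv), NaHCO3, CH2Cl2, −20 °C
Reagents that add atoms: mCPBA OOC(=O)c1cccc(Cl)c1
Why: Rubottom oxidation: the electron-rich silyl enol ether is epoxidised much faster than the 1,1-disubstituted alkene and from the α face (the β face at C9 is shielded by the syn-axial C14), and silyl transfer gives the 8α-silyloxy 9-ketone.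

Step 8
Reactants: 14 8α-(tert-butyldimethylsilyloxy)-3α-hydroxy-7α-isopropenyl-4β,5β-dimethyl-10αH-trans-decalin-9-one
Product: 15 8α-(tert-butyldimethylsilyloxy)-7α-isopropenyl-4β,5β-dimethyl-10αH-trans-decalin-3α,9α-diol
Conditions: NaBH4, CeCl3·7H2O, MeOH, −40 °C
Reagents that add atoms: none
Why: Luche-type hydride reduction in which attack anti to the axial C8–O bond (polar Felkin–Anh, the α face also being blocked by the silyl ether) delivers hydride from the β face and gives the equatorial 9α-alcohol, cis to O8.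

Step 9
Reactants: 15 8α-(tert-butyldimethylsilyloxy)-7α-isopropenyl-4β,5β-dimethyl-10αH-trans-decalin-3α,9α-diol; 16 hex-2-ynoic acid
Product: 17 3α,9α-bis(hex-2-ynoate) of 15
Conditions: 16 (2.5 equiv), DIC, DMAP (cat.), CH2Cl2, 0 °C → rt
Reagents that add atoms: hex-2-ynoic acid CCCC#CC(=O)O
Why: Steglich esterification of the two equatorial secondary alcohols while O8 is blocked, using the alkynoic acid because it has no alkene geometry to lose during acylation.

Step 10
Reactants: 17 3α,9α-bis(hex-2-ynoate) of 15
Product: 18 8α-(tert-butyldimethylsilyloxy)-7α-isopropenyl-4β,5β-dimethyl-10αH-trans-decalin-3α,9α-diyl bis[(Z)-hex-2-enoate]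
Conditions: H2 (1 atm), Pd/CaCO3–Pb(OAc)2 (Lindlar catalyst), quinoline, EtOAc, rt
Reagents that add atoms: none
Why: Lindlar semi-hydrogenation adds H2 syn to each ynoate to give both (Z)-enoates and stops there, the 1,1-disubstituted isopropenyl alkene not being reduced on the poisoned catalyst.

Step 11
Reactants: 18 8α-(tert-butyldimethylsilyloxy)-7α-isopropenyl-4β,5β-dimethyl-10αH-trans-decalin-3α,9α-diyl bis[(Z)-hex-2-enoate]
Product: 19 target CNP0420276.1
Conditions: HF·pyridine, THF, 0 °C → rt
Reagents that add atoms: none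
Why: Acidic fluoride cleavage of the axial silyl ether avoids base-induced acyl migration from O9 to O8 and enoate isomerisation, and touches no stereocentre.

**Compound list**
1 | 3-methylcyclohex-2-en-1-one | CC1=CC(=O)CCC1 | starting material
2 | vinylmagnesium bromide | C=C[Mg]Br | starting material
3 | 3-bromoprop-1-yne (propargyl bromide) | C#CCBr | starting material
4 | dimethylaluminium enolate of (S)-3-methyl-3-vinylcyclohexanone (enolate C=C toward the quaternary carbon) | C=C[C@@]1(C)CCCC(O[Al](C)C)=C1 | intermediate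
5 | 3-methyl-2-(prop-2-yn-1-yl)-3-vinylcyclohexan-1-one, quaternary carbon as in (S)-3-methyl-3-vinylcyclohexanone, C2 epimers | C#CCC1C(=O)CCC[C@]1(C)C=C | intermediate
6 | 3-methyl-6-(phenylselanyl)-2-(prop-2-yn-1-yl)-3-vinylcyclohexan-1-one, same quaternary carbon | C#CCC1C(=O)C([Se]c2ccccc2)CC[C@]1(C)C=C | intermediate
7 | 5-methyl-6-(prop-2-yn-1-yl)-5-vinylcyclohex-2-en-1-one, same quaternary carbon, C6 epimers | C#CCC1C(=O)C=CC[C@]1(C)C=C | intermediate
8 | 3-(6-methyl-2-oxo-6-vinylcyclohex-3-en-1-yl)propanal, same quaternary carbon | O=CCCC1C(=O)C=CC[C@]1(C)C=C | intermediate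
9 | 4β,5β-dimethyl-10αH-trans-decal-7-ene-3,9-dione | O=C1C=CC[C@]2(C)[C@@H](C)C(=O)CC[C@@H]12 | intermediate
10 | 2-bromopropene | C=C(C)Br | starting material
11 | lithium C9 enolate of 7α-isopropenyl-4β,5β-dimethyl-10αH-trans-decalin-3,9-dione | C=C(C)[C@@H]1C[C@]2(C)[C@@H](C)C(=O)CC[C@H]2C(O[Li])=C1 | intermediate
12 | 9-(tert-butyldimethylsilyloxy)-7α-isopropenyl-4β,5β-dimethyl-10αH-trans-decal-8-en-3-one | C=C(C)[C@@H]1C[C@]2(C)[C@@H](C)C(=O)CC[C@H]2C(O[Si](C)(C)C(C)(C)C)=C1 | intermediate
13 | 9-(tert-butyldimethylsilyloxy)-7α-isopropenyl-4β,5β-dimethyl-10αH-trans-decal-8-en-3α-ol | C=C(C)[C@@H]1C[C@]2(C)[C@@H](C)[C@H](O)CC[C@H]2C(O[Si](C)(C)C(C)(C)C)=C1 | intermediate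
14 | 8α-(tert-butyldimethylsilyloxy)-3α-hydroxy-7α-isopropenyl-4β,5β-dimethyl-10αH-trans-decalin-9-one | C=C(C)[C@@H]1C[C@]2(C)[C@@H](C)[C@H](O)CC[C@H]2C(=O)[C@@H]1O[Si](C)(C)C(C)(C)C | intermediate
15 | 8α-(tert-butyldimethylsilyloxy)-7α-isopropenyl-4β,5β-dimethyl-10αH-trans-decalin-3α,9α-diol | C=C(C)[C@@H]1C[C@]2(C)[C@@H](C)[C@H](O)CC[C@H]2[C@H](O)[C@@H]1O[Si](C)(C)C(C)(C)C | intermediate
16 | hex-2-ynoic acid | CCCC#CC(=O)O | starting material
17 | 3α,9α-bis(hex-2-ynoate) of 15 | C=C(C)[C@@H]1C[C@]2(C)[C@@H](C)[C@H](OC(=O)C#CCCC)CC[C@H]2[C@H](OC(=O)C#CCCC)[C@@H]1O[Si](C)(C)C(C)(C)C | intermediate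
18 | 3α,9α-bis[(Z)-hex-2-enoate] 8α-tert-butyldimethylsilyl ether | C=C(C)[C@@H]1C[C@]2(C)[C@@H](C)[C@H](OC(=O)/C=C\CCC)CC[C@H]2[C@H](OC(=O)/C=C\CCC)[C@@H]1O[Si](C)(C)C(C)(C)C | intermediate
19 | CNP0420276.1 | C=C(C)[C@@H]1C[C@]2(C)[C@@H](C)[C@H](OC(=O)/C=C\CCC)CC[C@H]2[C@H](OC(=O)/C=C\CCC)[C@@H]1O | target

**Step count and risks**

Total steps: 11. Longest linear sequence: 11 (the route is fully linear from 1).

Most likely to fail, with one fallback each:

- **Step 4 (ring A closure by hydroacylation).** The carbene-catalysed addition of an aliphatic aldehyde to a vinyl group on a quaternary carbon has no direct precedent. If it fails, the same C3–C4 bond is made by a crossed benzoin, setting out from 8. Wacker oxidation (PdCl2, CuCl, O2, DMF–H2O) converts the vinyl group into the methyl ketone 3-(6-acetyl-6-methyl-2-oxocyclohex-3-en-1-yl)propanal F1. A triazolium-derived carbene with Et3N then adds the C3 acyl anion to the C4 ketone (intramolecular aldehyde–ketone benzoin, six-membered ring) to give the α-ketol 5-hydroxy-4a,5-dimethyl-4a,5,8,8a-tetrahydronaphthalene-1,6(4H,7H)-dione F2. SmI2 (THF–MeOH, −78 °C) removes the tertiary α-hydroxyl, and DBU equilibration returns to the route at 9.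

- **Step 8 (facial selectivity at C9).** The syn-axial C14 methyl opposes the β-face attack that the axial silyloxy group favours, so the ratio is uncertain. If hydride comes mainly from the α face, the product is 8α-(tert-butyldimethylsilyloxy)-7α-isopropenyl-4β,5β-dimethyl-10αH-trans-decalin-3α,9β-diol F3, reached from 14 under the same reduction. Its unhindered equatorial 3α-OH is esterified first (16, 1 equiv, DIC, DMAP) to the 3-mono(hex-2-ynoate) of that diol F4. The axial 9β-OH is then esterified with inversion by a Mitsunobu reaction with 16 (PPh3, DIAD), which rejoins the route at 17.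

- **Step 1 (one-pot conjugate vinylation and enolate propargylation).** Alkylation of the aluminium enolate at a carbon next to the new quaternary centre may be low-yielding. If so, the two events are separated, setting out from 1. The same conjugate addition with aqueous work-up gives (S)-3-methyl-3-vinylcyclohexan-1-one F5. IBX (DMSO, 65 °C) can dehydrogenate it only toward C7, because the other β-carbon is quaternary, giving (S)-5-methyl-5-vinylcyclohex-2-en-1-one F6. Its kinetic α′-lithium enolate (LDA, THF, −78 °C) is alkylated with 3, which rejoins the route at 7.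

**Further compounds**
F1 | step 4 | 3-(6-acetyl-6-methyl-2-oxocyclohex-3-en-1-yl)propanal, quaternary carbon as in 8 | O=CCCC1C(=O)C=CC[C@]1(C)C(C)=O
F2 | step 4 | 5-hydroxy-4a,5-dimethyl-4a,5,8,8a-tetrahydronaphthalene-1,6(4H,7H)-dione, quaternary C4a as in 9 | O=C1C=CC[C@]2(C)C(C)(O)C(=O)CCC12
F3 | step 8 | 8α-(tert-butyldimethylsilyloxy)-7α-isopropenyl-4β,5β-dimethyl-10αH-trans-decalin-3α,9β-diol | C=C(C)[C@@H]1C[C@]2(C)[C@@H](C)[C@H](O)CC[C@H]2[C@@H](O)[C@@H]1O[Si](C)(C)C(C)(C)C
F4 | step 8 | 3α-(hex-2-ynoyloxy) derivative of F3 (9β-OH free) | C=C(C)[C@@H]1C[C@]2(C)[C@@H](C)[C@H](OC(=O)C#CCCC)CC[C@H]2[C@@H](O)[C@@H]1O[Si](C)(C)C(C)(C)C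
F5 | step 1 | (S)-3-methyl-3-vinylcyclohexan-1-one | C=C[C@@]1(C)CCCC(=O)C1
F6 | step 1 | (S)-5-methyl-5-vinylcyclohex-2-en-1-one | C=C[C@@]1(C)CC=CC(=O)C1
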